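A small charge of substrate, fed in portions while the reagent waits in the second phase, makes a short ledger, and I kept mine on the reagent, booking one reagent per target and two per over-reacted product.

| flask | substrate | reagent in the second phase | remark | time | volume of the second phase over the first |
|---|---|---|---|---|---|
| noon | 0.010 M (in portions, 3) | 1.3 equiv | run made earlier; portions every 3.0 h |  |  |
| dawn | 0.015 M (in portions, 3) | 1.3 equiv | run made earlier; portions every 3.0 h |  |  |
| flask | 0.020 M (in portions, 3) | 1.30 equiv | the portions of substrate follow each other after 3.0 h, the first at the start | 10 h | 0.25 |

- noon (time / h: over-reacted product / %, target / %): 1.50: 0.8, 2.4; 3.00: 0, 4.7; 5.00: 1.7, 10.9; 6.00: 1.5, 17.3; 8.00: 2.5, 22.9; 10.0: 2.1, 29.2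
- dawn (time / h: over-reacted product / %, target / %): 0.833: 0, 4.7; 1.33: 0, 4.6; 2.00: 0, 8.1; 4.00: 0, 12.6; 6.00: 1.9, 20.1; 10.0: 4.7, 34.2

(standard deviation of a reading: 1 percentage point)

- in the second phase: reagent in the second phase; everything else is in the first
- charges count per volume of the first phase; a concentration in a rate is the amount of a species over the volume of its own phase; every rate counts per litre of the first phase
- the earlier runs hold the two phases in the same ratio of volumes as the flask asked about

1. amount of over-reacted product in percent of the substrate charged, at 1.0 h, 4.0 h and 10 h

I closed the books on the dawn run at 10.0 h, in percent of the substrate charged:

reagent charged: 130%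
spent on target: 34.2%
spent on over-reacted product: 9.40%
unspent: 86.4%

More stayed unspent than was spent, so what I wanted from the books was the choice each reacting reagent made between substrate and target. A reacting reagent picks target over substrate in the proportion factor × target ÷ substrate, and although that proportion starts from zero and each portion of substrate cuts it back, I assumed as a rough stand-in for its mean half its last value:

over-reacted product = factor × half of the converted × target ÷ substrate left

The last readings had converted 31.3% at noon and 38.9% at dawn, and pooling both gave 0.388, my selectivity factor, how readily one target takes a reagent compared with one substrate. The symmetric case, where the two are alike, stands at 1, and this reading lay below it, though it rests on 2.1% and 4.7%, each good to 1 percentage point.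

The charges stand evenly spaced, so I extended the converted amount by the same step to 46.5% for the flask at 10 h, and the formula then gave me 6.71% of over-reacted product. The forecast, at 0.07%, 0.9% and 5.5%, stood lower at the end, stepping through the portions “with the second step using reagent too”.

The flask gave 0.115%, 1.52% and 8.25%.

    reagent in the reaction phase ⇌ reagent in the second phase, rate k1*([reagent in the reaction phase] - [reagent in the second phase]/K1) per volume of the first phase (partition coefficient = 0.493, kL = 8.76 h⁻¹)
    substrate + reagent in the reaction phase → target (k = 5.96 L mol⁻¹ h⁻¹)
    reagent in the reaction phase + target → over-reacted product (k = 2.44 L mol⁻¹ h⁻¹)

At 10.0 h the flask held 50.8% substrate and 40.9% target, and with these amounts my factor gave 7.67% of over-reacted product against the 8.25% found. In the simulated flask with twice the substrate and the other amounts as they were, over-reacted product came to 5.43%, which the same formula, read backwards, paired with 37.4% of target.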